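Take logarithms of both the electrophile left and the time, and what looks like a stall in a closed flask of electrophile and nucleophile becomes a nearly straight line within the scatter of the readings.

| flask | electrophile | nucleophile | remark | time |
|---|---|---|---|---|
| west | 0.058 M | 0.172 M | run made earlier |  |
| south-east | 0.043 M | 0.172 M | run made earlier |  |
| ash | 0.086 M | 0.170 M |  | 10 d |
| maple | 0.086 M | 0.340 M |  | 10 d |

- west (time / d: electrophile / %, target / %): 0.417: 85, 10; 1.25: 75, 14; 2.00: 68, 16; 3.00: 66, 23; 5.00: 60, 22; 6.00: 58, 24
- south-east (time / d: electrophile / %, target / %): 0.417: 82, 14; 1.25: 74, 17; 2.00: 68, 16; 3.00: 62, 22; 5.00: 59, 20; 6.00: 58, 21

(each reading ± 2 percentage points)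

- the numbers in the tables scatter with a standard deviation of 2 percentage points

1. part of the electrophile that has reacted at the end, ash
2. part of the electrophile that has reacted at the end, maple
3. what raising the concentration of nucleophile from its lowest to its highest value here does to the part of the electrophile that has reacted (changes below 5 percentage points count as none) (it falls / no change / it rises)

From the first reading to the last, time grows 14.4-fold, while the electrophile left falls from 85% to 58% in west and from 82% to 58% in south-east. Averaged over both runs, that reads as 0.137 for the log slope: the powers of ten of electrophile lost per power of ten of time.

Time is the first setting. Going from 6.00 d to 10 d adds 0.222 of a power of ten, so by hand the electrophile left loses 0.0304 of a power of ten.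

The electrophile charge is the second. With the nucleophile charge held, a step first order in electrophile leaves percentages unchanged, and the last readings agree: charges of 0.043 M and 0.058 M both read 58% left. This reckoning therefore makes no correction, although the new charge of 0.086 M lies above both.

The nucleophile charge is the third, and no run varies it. The reckoning assumes that nucleophile destroys itself at a rate growing with its own concentration, so that charge and time count as one product. Against west, that product grows 1.65-fold for ash, giving 45.8% reacted, and 3.29-fold for maple, giving 50.7%. The reckoned rise of 4.9 points sits on the margin of 5 points.

The forecast gives 44% (37% to 52%) for ash and 60% (48% to 73%) for maple, with the trend "it rises", on the grounds of “reversible uptake of the electrophile”; it stands below this reckoning for ash and above it for maple.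

    electrophile + nucleophile → acid set free + target (k = 0.150 /M/h)
    nucleophile + acid set free ⇌ protonated nucleophile, settled at all times (K = 11000 /M)
    target ⇌ isomer of the product (K = 0.840, k = 0.0690 /h)
    2 nucleophile → homo dimer (k = 0.310 /M/h)
    nucleophile ⇌ dormant form (K = 0.300, k = 0.0170 /h)

The flask gives 39.2% for ash, with nucleophile, the limiting reagent, down to 1.0% of its charge, and 50.7% for maple; as for the part of the electrophile reacted when the nucleophile charge goes up, it rises, by 11 points. Ash stands below the reckoned value, and west recharged with ash's electrophile at its last reading time drops from 41.0% to 37.0% reacted. In maple, the log slope carries 53.4% left at 5.00 d to 48.6% at 10.0 d, and the flask holds 49.3%. Carried to 10 d at west's own charges, the log slope takes 41.0% reacted to 45.0%, and that run reaches 44.6%.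

The runs are calculated from invented constants, and the scatter is random.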